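## The problem

The target is a hexacyclic spiro-biflavonoid. A 5,7-dihydroxychroman-4-one (aromatic ring A, heterocyclic ring C) shares its C-2 with the sp3 carbon C-1' of a cross-conjugated cyclohexa-2',5'-dien-4'-one. A dihydrofuran links the C-3 carbinol carbon, through a benzylic CH(4-hydroxyphenyl)–O unit (C-α), to enol carbon C-2' of one dienone arm. A 2-aryl-3-hydroxy-dihydropyran (C-2'', C-3'', C-4'') is fused across C-5'/C-6' of the other arm.

Five stereocentres have to be set: C-3 (R, tertiary alcohol), spiro C-2 (S), C-α (S, aryl cis to the 3-OH) and the cis pyran pair (2''S,3''S). The first three depend on one another. A five-membered ring can only be cis-fused to the chromanone, so C-3 decides which dienone arm the furan uses and hence the spiro configuration, and the bicycle directs the aryl group at C-α to its open face. The pyran pair lies beyond the flat dienone, cannot be induced by the core and must be brought in ready-made.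

Three features will not survive rough treatment. The alkoxide of the tertiary α-ketol can cleave the C-2–C-3 bond with aromatisation of the dienone. The two para-hydroxybenzylic enol ethers of vinylogous-ester type ionise with acid and open to quinone methides with base, and the cis pyran is epimerisable at C-2''. The dienone itself is prone to rearrangement.

The feature that makes the key step possible is that the C-4 ketone and the C-3 tertiary carbinol form an α-ketol. This is the product of adding a ring-A aroyl anion to a ketone held on C-2 by the aryl ether oxygen O-1. Before the furan and pyran exist, C-2 carries two identical methoxy-enone arms and is not stereogenic, so this addition creates exactly one stereocentre.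

## Retrosynthesis

**Unveiling.** Target 32 is traced to its penta-O-benzyl ether 31 by cutting five O–benzyl bonds (four phenolic, one on the pyran alcohol). Benzyl is chosen because it survives organolithium reagents, fluoride released in SNAr, the carbene, DDQ and dilute acid, and leaves in one neutral step. Silyl ethers on ring A would not survive the fluoride of the aryl-ether formation, and acetal groups would need acid at the end. The forward step must cleave O–benzyl bonds without touching the two ring benzylic C–O bonds.

**Pyran ring.** In 31 the enol-ether bond C-6'–O and the C-5'–C-4'' bond are cut, through the open 2-alkyl-1,3-dione 29, to vinylogous acid 17 and aldehyde 27. Cutting here, and not carrying a finished flavan unit through the synthesis, keeps the dienone symmetric until after the key step and lets both pyran stereocentres arrive in one enantiopure three-carbon piece. Forward, a Knoevenagel condensation with in situ transfer hydrogenation joins C-5' to the aldehyde carbon, and cyclodehydration closes the ring with retention at both stereocentres. A threo (2R,3S) aldehyde therefore gives the cis pyran. The ring must close on C-6' and not on C-4'. This is expected because C-4' is the carbonyl of the vinylogous ester formed with the furan oxygen, whereas C-6' is ketone-like. O-2 of 27 is benzylated so that only the six-membered ring can form.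

**Furan ring.** The C-α–O bond of 17 is cut back to a benzylic CH2 and a free enol in trione 16, obtained from the bis(methyl enol ether) 14 by hydrolysis. The alternative of carrying an oxygen on C-α from the start would put a stereocentre next to the ketone of the key step. Hydrolysing both enol ethers avoids any need to tell the arms apart. Only the arm cis to the benzyl group can reach C-α, and the enol left on the other arm is exactly the nucleophile needed for the pyran. The forward step is a DDQ oxidative cyclisation that sets the spiro centre and C-α.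

**Key disconnection.** The C-3–C-4 bond of 14 is cut to give aldehyde–ketone 13. This removes the chromanone ring and the only stereocentre, and leaves an achiral precursor. Forward, a chiral triazolium carbene must add the aldehyde as an acyl anion equivalent to one enantiotopic face of the ketone.

**Aryl ether and ketone.** The ketone of 13 is masked as the dithiane in 12. The O-1–aryl bond of 12 is cut to tertiary quinol 7 and fluoroaldehyde 10 (SNAr). The ether bond is made while the acyl group is still a dithiane, so that no α-ketol alkoxide or enolisable benzyl ketone meets the base.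

**Simple fragments.** Quinol 7 comes from lithiated dithiane 4 and quinone 5 by C–C bond formation at the one ketone-like carbonyl of 5. Dithiane 4 comes from 1 and 2. Fluoroaldehyde 10 comes from 8 by twofold SNAr with benzyl alcohol.

**Side-chain aldehyde.** Aldehyde 27 is traced through alcohol 26 and silyl ether 25 to aldol adduct 24, made from glycolyl imide 21 and aldehyde 22. Imide 21 comes from 18 and 19. A dihydroxylation of a cinnamate would give the same threo diol, but with two free hydroxyls that would then have to be told apart. The glycolate aldol delivers O-2 benzylated and O-3 free.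

## Roads not taken

Alternative 1: Here the C-3–C-2 bond and the O-1–aryl bond are cut together. Forward, an enediolate generated next to an ortho-fluoroaroyl ketone would add to the more electrophilic carbonyl of a quinone that already carries the pyran ring, and the resulting tertiary alkoxide would displace the fluoride, giving the penta-O-benzyl target A1 (the same compound as 31) in one operation.
- Merits: the union is very convergent, the SNAr is intramolecular (easier than the intermolecular one in step 4), and the pyran needs no late annulation, so the regiochemical question of step 15 never arises. In these respects it is better than the chosen plan.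
- Weak points: the quinone carbonyl is already flanked by two different arms, so the spiro centre and C-3 must both be set by substrate control from remote stereocentres. An enediolate is also a strong reductant facing a quinone, so electron transfer to give hydroquinone and 1,2-diketone is the likely course.
- Comparison: the chosen plan offers a redox-neutral, catalyst-controlled step that creates a single stereocentre on a non-stereogenic dienone.

Alternative 2: Here the C-3–C-α bond and the furan O–C-2' bond are cut. Forward, the zinc enediolate of a spiro 3-hydroxychromanone lacking the benzyl group would add to aldehyde 22, and the new alkoxide would add to the cis methoxy-enone arm and expel methoxide, giving the tetracyclic core A2 with one methoxy arm left.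
- Merits: no C–H oxidation is needed (an advantage over step 8), and the surviving methoxy group would direct the later pyran closure by its leaving-group position (an advantage over step 15).
- Weak points: three stereocentres (C-3, C-α, spiro) arise at once from a planar enediolate, and the aldol is reversible. The enediolate carbon also sits β to the aryl ether oxygen on the spiro carbon, so elimination to a quinone methide with ring opening threatens.
- Comparison: the chosen plan never makes C-3 a carbanion and asks its key step for one stereocentre under a precedented catalyst type, at the price of a separate oxidative furan closure.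

Alternative 3: Here the bond between the spiro carbon and C-6' is cut, so the dienone ring is built last from an open chain. Forward, deprotonation of the ring-fusion CH next to O-1 would give an extended enolate that attacks a ketene O,S-acetal carbon and expels methanethiolate, giving the 3-O-triethylsilyl penta-O-benzyl target A3.
- Merits: there is no quinone chemistry and no question of which arm or which oxygen. The pyran regiochemistry is fixed by construction and the tertiary alcohol is protected against retro-aldol cleavage. In these respects it is safer than the chosen plan.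
- Weak points: the cyclisation substrate already needs four stereocentres, the furan-fused chromanone and the ketene acetal, so the sequence is long and linear. The carbanion at the ring fusion also has the silyloxy group at C-3 in a β position, which invites elimination.
- Comparison: the chosen plan offers three simple fragments, a short longest sequence and a key step of a known catalytic type.

Key step: step 6

Assumption: the sense of induction of the aminoindanol-derived triazolium salt is taken by analogy with simpler 2-(2-oxoalkoxy)benzaldehydes; if the (5aR,10bS) salt gave the (3S) carbinol, its (5aS,10bR) enantiomer would be used with no other change.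

Remark: the enolised 1,3-diones 15, 16, 17, 29 and 30 are tautomer mixtures and are written as one tautomer.

## Route

Step 1
Reactants: 1 1,3-dithiane; 2 4-(benzyloxy)benzyl chloride
Product: 4 2-[4-(benzyloxy)benzyl]-1,3-dithiane, via 2-lithio-1,3-dithiane 3 (not isolated)
Conditions: n-BuLi, THF, −30 °C; then 2, −78 °C → rt
Reagents that add atoms: none
Why: Corey–Seebach alkylation; the lithiated dithiane displaces the benzylic chloride in an SN2 reaction, the standard route to 2-benzyl-1,3-dithianes.

Step 2
Reactants: 4 2-[4-(benzyloxy)benzyl]-1,3-dithiane; 5 2,6-dimethoxy-1,4-benzoquinone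
Product: 7 4-{2-[4-(benzyloxy)benzyl]-1,3-dithian-2-yl}-4-hydroxy-3,5-dimethoxycyclohexa-2,5-dien-1-one, via 2-lithio-2-[4-(benzyloxy)benzyl]-1,3-dithiane 6 (not isolated)
Conditions: n-BuLi, THF, −30 °C; cannulated into 5, THF, −78 °C; AcOH quench at −78 °C
Reagents that add atoms: none
Why: 1,2-Addition of a Corey–Seebach acyl anion equivalent to a quinone carbonyl. Only C-1 of 5 (between the methoxy-bearing carbons) is a ketone-like carbonyl, C-4 being the carbonyl of two vinylogous esters, so the organolithium should add at C-1 and leave two identical methoxy-enone arms.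

Step 3
Reactants: 8 2,4,6-trifluorobenzaldehyde
Product: 10 2,4-bis(benzyloxy)-6-fluorobenzaldehyde, via 4-(benzyloxy)-2,6-difluorobenzaldehyde 9 (not isolated)
Conditions: BnOH (2.1 equiv), NaH, THF/DMF, 0 °C → rt
Reagents that add atoms: benzyl alcohol, OCc1ccccc1
Why: Twofold nucleophilic aromatic substitution (SNAr); the para fluoride should go first, then one of the two equivalent ortho fluorides. The third stays because two alkoxy donors now weaken the activating aldehyde.

Step 4
Reactants: 7 4-{2-[4-(benzyloxy)benzyl]-1,3-dithian-2-yl}-4-hydroxy-3,5-dimethoxycyclohexa-2,5-dien-1-one; 10 2,4-bis(benzyloxy)-6-fluorobenzaldehyde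
Product: 12 2,4-bis(benzyloxy)-6-[(1-{2-[4-(benzyloxy)benzyl]-1,3-dithian-2-yl}-2,6-dimethoxy-4-oxocyclohexa-2,5-dien-1-yl)oxy]benzaldehyde, via potassium alkoxide of the quinol 11 (not isolated)
Conditions: KN(SiMe3)2, THF, −78 °C; then 10, 18-crown-6, THF/DMF, −40 °C → rt
Reagents that add atoms: none
Why: SNAr etherification of a tertiary alkoxide on an ortho-fluorobenzaldehyde; 10 has a single fluoride, ortho to the aldehyde, so the site is unambiguous. The dithiane keeps the future ketone masked, so no enolisable or cleavable acyl group is exposed to the alkoxide.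

Step 5
Reactants: 12 2,4-bis(benzyloxy)-6-[(1-{2-[4-(benzyloxy)benzyl]-1,3-dithian-2-yl}-2,6-dimethoxy-4-oxocyclohexa-2,5-dien-1-yl)oxy]benzaldehyde
Product: 13 2,4-bis(benzyloxy)-6-[(1-{[4-(benzyloxy)phenyl]acetyl}-2,6-dimethoxy-4-oxocyclohexa-2,5-dien-1-yl)oxy]benzaldehyde
Conditions: PhI(O2CCF3)2, MeCN/H2O 9:1, 0 °C
Reagents that add atoms: water, O
Why: Oxidative dithiane hydrolysis with a hypervalent iodine reagent, fast at 0 °C and tolerant of aldehydes. The short cold reaction limits hydrolytic loss of the acyl group from the dienone carbon.

Step 6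
Reactants: 13 2,4-bis(benzyloxy)-6-[(1-{[4-(benzyloxy)phenyl]acetyl}-2,6-dimethoxy-4-oxocyclohexa-2,5-dien-1-yl)oxy]benzaldehyde
Product: 14 (3R)-5,7-bis(benzyloxy)-3-[4-(benzyloxy)benzyl]-3-hydroxy-2',6'-dimethoxyspiro[chromane-2,1'-cyclohexa-2',5'-diene]-4,4'-dione
Conditions: (5aR,10bS)-2-phenyl-5a,10b-dihydro-4H,6H-indeno[2,1-b][1,2,4]triazolo[4,3-d][1,4]oxazin-2-ium tetrafluoroborate (15 mol%), Et3N (15 mol%), toluene, rt
Reagents that add atoms: none
Why: The triazolylidene formed from the salt and Et3N adds to the aldehyde, and proton transfer gives the Breslow intermediate (an acyl anion equivalent), which attacks the tethered ketone; proton transfer and loss of the carbene then leave the α-hydroxy ketone. The closest known reaction type is the chiral triazolium-catalysed intramolecular aldehyde–ketone crossed benzoin of 2-(2-oxoalkoxy)benzaldehydes to 3-hydroxychroman-4-ones with a quaternary carbinol. The chromanone ring closes 6-exo-trig, the ketone C=O being exocyclic to the ring that forms. The only new stereocentre, C-3, is set by the catalyst: the fused aminoindanol backbone and the N-aryl group shield one face of the acyl anion equivalent, so one enantiotopic face of the ketone is attacked, and because C-2 carries two identical arms no substrate stereocentre interferes. The step needs chemoselectivity for the ketone over the dienone carbonyl and over intermolecular homo-benzoin: the dienone C=O is a doubly vinylogous ester and inert to the carbene, and the doubly ortho-oxygenated aldehyde is too hindered to dimerise while the ketone sits within reach. It also needs the adduct to survive, which is why only a catalytic amount of a weak amine base is used: the intermediate C-3 alkoxide should be protonated intramolecularly before it can cleave the C-2–C-3 bond with aromatisation of the dienone.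

Step 7
Reactants: 14 (3R)-5,7-bis(benzyloxy)-3-[4-(benzyloxy)benzyl]-3-hydroxy-2',6'-dimethoxyspiro[chromane-2,1'-cyclohexa-2',5'-diene]-4,4'-dione
Product: 16 (3R)-5,7-bis(benzyloxy)-3-[4-(benzyloxy)benzyl]-2',3,6'-trihydroxyspiro[chromane-2,1'-cyclohexa-2',5'-diene]-4,4'-dione, via the mono-methyl enol ether 15 (not isolated)
Conditions: 2 M aq. HCl, THF, 50 °C
Reagents that add atoms: water, O
Why: Acid hydrolysis of vinylogous methyl esters (water adds to the protonated dienone, methanol leaves). Acid is used and not base because a C-3 alkoxide would trigger retro-aldol cleavage; benzyl ethers and the α-ketol tolerate dilute acid, and the arms stay identical so C-2 remains non-stereogenic.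

Step 8
Reactants: 16 (3R)-5,7-bis(benzyloxy)-3-[4-(benzyloxy)benzyl]-2',3,6'-trihydroxyspiro[chromane-2,1'-cyclohexa-2',5'-diene]-4,4'-dione
Product: 17 tetracyclic vinylogous acid (O-2' of 16 bonded to C-α; dihydrofuran cis-fused to the chromanone; 3R; C-α S with the 4-(benzyloxy)phenyl group cis to the 3-OH; 6'-OH free)
Conditions: DDQ (1.2 equiv), 4 Å MS, 1,4-dioxane, rt → 50 °C
Reagents that add atoms: none
Why: DDQ oxidative cyclisation: hydride abstraction from the para-alkoxybenzyl CH2 gives a quinone-methide-like cation that is captured 5-exo by an enol oxygen. Only the arm cis to the benzyl group can reach it, because a five-membered ring must be cis-fused to the chromanone, so the C-3 centre fixes the spiro configuration. The aryl group should settle on the open face, cis to the small 3-OH, and the benzylic ether can equilibrate to this isomer under the acidic hydroquinone by-product.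

Step 9
Reactants: 18 (R)-4-benzyloxazolidin-2-one; 19 (benzyloxy)acetyl chloride
Product: 21 (R)-4-benzyl-3-[(benzyloxy)acetyl]oxazolidin-2-one, via lithium (R)-4-benzyl-2-oxooxazolidin-3-ide 20 (not isolated)
Conditions: n-BuLi, THF, −78 °C; then 19, −78 → 0 °C
Reagents that add atoms: none
Why: N-Acylation of a lithiated Evans oxazolidinone with an acid chloride.

Step 10
Reactants: 21 (R)-4-benzyl-3-[(benzyloxy)acetyl]oxazolidin-2-one; 22 4-(benzyloxy)benzaldehyde
Product: 24 (R)-4-benzyl-3-{(2R,3S)-2-(benzyloxy)-3-[4-(benzyloxy)phenyl]-3-hydroxypropanoyl}oxazolidin-2-one, via the (Z)-dibutylboron enolate 23 (not isolated)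
Conditions: Bu2BOTf, Et3N, CH2Cl2, −78 → 0 °C; then 22, −78 → 0 °C; pH 7 buffer, MeOH, 30% H2O2
Reagents that add atoms: none
Why: Evans boron glycolate syn-aldol: the (Z)-enolate reacts through a Zimmerman–Traxler chair and the benzyl group of the auxiliary shields one enolate face, which should set both centres as (2R,3S) (threo). The two oxygens arrive already differentiated, O-2 benzylated and O-3 free.

Step 11
Reactants: 24 (R)-4-benzyl-3-{(2R,3S)-2-(benzyloxy)-3-[4-(benzyloxy)phenyl]-3-hydroxypropanoyl}oxazolidin-2-one
Product: 25 (R)-4-benzyl-3-{(2R,3S)-2-(benzyloxy)-3-[4-(benzyloxy)phenyl]-3-[(triethylsilyl)oxy]propanoyl}oxazolidin-2-one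
Conditions: Et3SiCl, imidazole, DMF, 0 °C
Reagents that add atoms: chlorotriethylsilane, CC[Si](Cl)(CC)CC
Why: Silylation of a secondary alcohol; the triethylsilyl ether blocks retro-aldol cleavage and can later be removed without touching the benzyl ethers.

Step 12
Reactants: 25 (R)-4-benzyl-3-{(2R,3S)-2-(benzyloxy)-3-[4-(benzyloxy)phenyl]-3-[(triethylsilyl)oxy]propanoyl}oxazolidin-2-one
Product: 26 (2S,3S)-2-(benzyloxy)-3-[4-(benzyloxy)phenyl]-3-[(triethylsilyl)oxy]propan-1-ol
Conditions: LiBH4, MeOH (1 equiv), THF, 0 °C
Reagents that add atoms: none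
Why: Reductive cleavage of the N-acyl oxazolidinone to the primary alcohol with recovery of the auxiliary. The change of descriptor at C-2 is only a change of priorities.

Step 13
Reactants: 26 (2S,3S)-2-(benzyloxy)-3-[4-(benzyloxy)phenyl]-3-[(triethylsilyl)oxy]propan-1-ol
Product: 27 (2R,3S)-2-(benzyloxy)-3-[4-(benzyloxy)phenyl]-3-[(triethylsilyl)oxy]propanal
Conditions: Dess–Martin periodinane, CH2Cl2, 0 °C → rt
Reagents that add atoms: none
Why: Dess–Martin oxidation of a primary alcohol under non-basic conditions, which should not epimerise the α-alkoxy aldehyde; the aldehyde is used at once.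

Step 14
Reactants: 17 tetracyclic vinylogous acid; 27 (2R,3S)-2-(benzyloxy)-3-[4-(benzyloxy)phenyl]-3-[(triethylsilyl)oxy]propanal
Product: 29 C-5'-alkylated dione (17 carrying the (2S,3S)-2-(benzyloxy)-3-[4-(benzyloxy)phenyl]-3-[(triethylsilyl)oxy]propyl group on C-5'), via the Knoevenagel alkylidene dione 28 (not isolated)
Conditions: diethyl 2,6-dimethyl-1,4-dihydropyridine-3,5-dicarboxylate (Hantzsch ester, 1.1 equiv), L-proline (10 mol%), CH2Cl2, rt
Reagents that add atoms: none
Why: Three-component reductive alkylation of a cyclic 1,3-dione: Knoevenagel condensation at C-5', the only carbon between two carbonyls, followed at once by Hantzsch ester transfer hydrogenation of the alkylidene dione, which prevents a second Michael addition. The stereocentres of 27 take no part, and α-alkoxy aldehydes are known to pass through this reaction without epimerisation.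

Step 15
Reactants: 29 C-5'-alkylated dione
Product: 31 penta-O-benzyl ether of the target, via the desilylated benzylic alcohol 30 (not isolated)
Conditions: HF·pyridine, pyridine, THF, 0 °C; then PPTS, 4 Å MS, CH2Cl2, rt
Reagents that add atoms: none
Why: Desilylation followed by acid-catalysed cyclodehydration (hemiketal formation and loss of water), the usual closure of 2-(3-hydroxyalkyl)-1,3-diones to fused dihydropyrans. The benzylic hydroxyl should add to C-6', the ketone-type carbonyl flanking C-5', because C-4' is the carbonyl of the vinylogous ester with the furan oxygen; only a six-membered ring can form since O-3'' is benzylated. No bond to a stereocentre is broken, so the threo side chain gives the 2'',3''-cis pyran.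

Step 16
Reactants: 31 penta-O-benzyl ether of the target
Product: 32 target CNP0170480.5 (3R; spiro C-2 S; C-α S; pyran 2''S,3''S)
Conditions: H2 (1 atm), Pd(OH)2/C, EtOAc/MeOH, rt
Reagents that add atoms: none
Why: Catalytic hydrogenolysis of benzyl ethers under neutral conditions, the customary last step for flavan-3-ol polyphenols. The primary O-benzyl groups should cleave much faster than the two secondary, ring-embedded benzylic C–O bonds and the enol-ether double bonds, so the reaction is stopped when five equivalents of toluene have formed.

## Compound list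

1 | 1,3-dithiane | C1CSCSC1 | starting material
2 | 4-(benzyloxy)benzyl chloride | ClCc1ccc(OCc2ccccc2)cc1 | starting material
3 | 2-lithio-1,3-dithiane | [Li]C1SCCCS1 | intermediate
4 | 2-[4-(benzyloxy)benzyl]-1,3-dithiane | C(c1ccc(OCc2ccccc2)cc1)C1SCCCS1 | intermediate
5 | 2,6-dimethoxy-1,4-benzoquinone | COC1=CC(=O)C=C(OC)C1=O | starting material
6 | 2-lithio-2-[4-(benzyloxy)benzyl]-1,3-dithiane | [Li]C1(Cc2ccc(OCc3ccccc3)cc2)SCCCS1 | intermediate
7 | 4-{2-[4-(benzyloxy)benzyl]-1,3-dithian-2-yl}-4-hydroxy-3,5-dimethoxycyclohexa-2,5-dien-1-one | O=C1C=C(OC)C(O)(C2(Cc3ccc(OCc4ccccc4)cc3)SCCCS2)C(OC)=C1 | intermediate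
8 | 2,4,6-trifluorobenzaldehyde | O=Cc1c(F)cc(F)cc1F | starting material
9 | 4-(benzyloxy)-2,6-difluorobenzaldehyde | O=Cc1c(F)cc(OCc2ccccc2)cc1F | intermediate
10 | 2,4-bis(benzyloxy)-6-fluorobenzaldehyde | O=Cc1c(F)cc(OCc2ccccc2)cc1OCc1ccccc1 | intermediate
11 | potassium alkoxide of quinol 7 | [K+].[O-]C1(C2(Cc3ccc(OCc4ccccc4)cc3)SCCCS2)C(OC)=CC(=O)C=C1OC | intermediate
12 | 2,4-bis(benzyloxy)-6-[(1-{2-[4-(benzyloxy)benzyl]-1,3-dithian-2-yl}-2,6-dimethoxy-4-oxocyclohexa-2,5-dien-1-yl)oxy]benzaldehyde | O=C1C=C(OC)C(Oc2cc(OCc3ccccc3)cc(OCc3ccccc3)c2C=O)(C2(Cc3ccc(OCc4ccccc4)cc3)SCCCS2)C(OC)=C1 | intermediate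
13 | 2,4-bis(benzyloxy)-6-[(1-{[4-(benzyloxy)phenyl]acetyl}-2,6-dimethoxy-4-oxocyclohexa-2,5-dien-1-yl)oxy]benzaldehyde | O=C1C=C(OC)C(Oc2cc(OCc3ccccc3)cc(OCc3ccccc3)c2C=O)(C(=O)Cc2ccc(OCc3ccccc3)cc2)C(OC)=C1 | intermediate
14 | (3R)-5,7-bis(benzyloxy)-3-[4-(benzyloxy)benzyl]-3-hydroxy-2',6'-dimethoxyspiro[chromane-2,1'-cyclohexa-2',5'-diene]-4,4'-dione | O=C1C=C(OC)C2(Oc3cc(OCc4ccccc4)cc(OCc4ccccc4)c3C(=O)[C@@]2(O)Cc2ccc(OCc3ccccc3)cc2)C(OC)=C1 | intermediate
15 | (3R)-mono-methyl enol ether (2'-hydroxy-6'-methoxy analogue of 14, both epimers at the spiro carbon) | O=C1C=C(O)C2(Oc3cc(OCc4ccccc4)cc(OCc4ccccc4)c3C(=O)[C@@]2(O)Cc2ccc(OCc3ccccc3)cc2)C(OC)=C1 | intermediate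
16 | (3R)-5,7-bis(benzyloxy)-3-[4-(benzyloxy)benzyl]-2',3,6'-trihydroxyspiro[chromane-2,1'-cyclohexa-2',5'-diene]-4,4'-dione | O=C1C=C(O)C2(Oc3cc(OCc4ccccc4)cc(OCc4ccccc4)c3C(=O)[C@@]2(O)Cc2ccc(OCc3ccccc3)cc2)C(O)=C1 | intermediate
17 | tetracyclic vinylogous acid (furan closed from O-2' to C-α; 3R; C-α S, aryl cis to 3-OH; 6'-OH free) | O=C1C=C2O[C@@H](c3ccc(OCc5ccccc5)cc3)[C@]3(O)C(=O)c4c(OCc5ccccc5)cc(OCc5ccccc5)cc4O[C@]23C(O)=C1 | intermediate
18 | (R)-4-benzyloxazolidin-2-one | O=C1N[C@H](Cc2ccccc2)CO1 | starting material
19 | (benzyloxy)acetyl chloride | ClC(=O)COCc1ccccc1 | starting material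
20 | lithium (R)-4-benzyl-2-oxooxazolidin-3-ide | [Li]N1[C@H](Cc2ccccc2)COC1=O | intermediate
21 | (R)-4-benzyl-3-[(benzyloxy)acetyl]oxazolidin-2-one | O=C(COCc1ccccc1)N1[C@H](Cc2ccccc2)COC1=O | intermediate
22 | 4-(benzyloxy)benzaldehyde | O=Cc1ccc(OCc2ccccc2)cc1 | starting material
23 | (Z)-dibutylboron enolate of 21 | CCCCB(CCCC)O/C(=C\OCc1ccccc1)N1[C@H](Cc2ccccc2)COC1=O | intermediate
24 | (R)-4-benzyl-3-{(2R,3S)-2-(benzyloxy)-3-[4-(benzyloxy)phenyl]-3-hydroxypropanoyl}oxazolidin-2-one | O=C([C@H](OCc1ccccc1)[C@H](c1ccc(OCc2ccccc2)cc1)O)N1[C@H](Cc2ccccc2)COC1=O | intermediate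
25 | (R)-4-benzyl-3-{(2R,3S)-2-(benzyloxy)-3-[4-(benzyloxy)phenyl]-3-[(triethylsilyl)oxy]propanoyl}oxazolidin-2-one | O=C([C@H](OCc1ccccc1)[C@H](c1ccc(OCc2ccccc2)cc1)O[Si](CC)(CC)CC)N1[C@H](Cc2ccccc2)COC1=O | intermediate
26 | (2S,3S)-2-(benzyloxy)-3-[4-(benzyloxy)phenyl]-3-[(triethylsilyl)oxy]propan-1-ol | OC[C@H](OCc1ccccc1)[C@H](c1ccc(OCc2ccccc2)cc1)O[Si](CC)(CC)CC | intermediate
27 | (2R,3S)-2-(benzyloxy)-3-[4-(benzyloxy)phenyl]-3-[(triethylsilyl)oxy]propanal | O=C[C@H](OCc1ccccc1)[C@H](c1ccc(OCc2ccccc2)cc1)O[Si](CC)(CC)CC | intermediate
28 | Knoevenagel alkylidene dione (C-5'=CH–side chain, alkene geometry not defined) | O=C1C=C2O[C@@H](c3ccc(OCc5ccccc5)cc3)[C@]3(O)C(=O)c4c(OCc5ccccc5)cc(OCc5ccccc5)cc4O[C@]23C(=O)C1=C[C@H](OCc1ccccc1)[C@H](c1ccc(OCc2ccccc2)cc1)O[Si](CC)(CC)CC | intermediate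
29 | C-5'-alkylated dione (side chain (2S,3S)-2-(benzyloxy)-3-[4-(benzyloxy)phenyl]-3-[(triethylsilyl)oxy]propyl) | O=C1C=C2O[C@@H](c3ccc(OCc5ccccc5)cc3)[C@]3(O)C(=O)c4c(OCc5ccccc5)cc(OCc5ccccc5)cc4O[C@]23C(O)=C1C[C@H](OCc1ccccc1)[C@H](c1ccc(OCc2ccccc2)cc1)O[Si](CC)(CC)CC | intermediate
30 | desilylated benzylic alcohol of 29 | O=C1C=C2O[C@@H](c3ccc(OCc5ccccc5)cc3)[C@]3(O)C(=O)c4c(OCc5ccccc5)cc(OCc5ccccc5)cc4O[C@]23C(O)=C1C[C@H](OCc1ccccc1)[C@H](c1ccc(OCc2ccccc2)cc1)O | intermediate
31 | penta-O-benzyl ether of the target | O=C1C=C2O[C@@H](c3ccc(OCc5ccccc5)cc3)[C@]3(O)C(=O)c4c(OCc5ccccc5)cc(OCc5ccccc5)cc4O[C@]23C2=C1C[C@H](OCc1ccccc1)[C@H](c1ccc(OCc3ccccc3)cc1)O2 | intermediate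
32 | target CNP0170480.5 | O=C1C=C2O[C@@H](c3ccc(O)cc3)[C@]3(O)C(=O)c4c(O)cc(O)cc4O[C@]23C2=C1C[C@H](O)[C@H](c1ccc(O)cc1)O2 | target

## Step count and least certain steps

Total: 16 steps. Longest linear sequence: 10 steps (steps 1, 2, 4, 5, 6, 7, 8, 14, 15, 16). Step 3 and steps 9–13 are side branches.

**Step 6 (key step).** The Breslow intermediate may form too slowly from the doubly ortho-oxygenated, electron-rich aldehyde. Base-mediated transfer of the arylacetyl group away from the dienone carbon (with aromatisation) or poor face discrimination could then take over. Fallback, from 13 back to 14: give up catalyst control. The small achiral carbene from 3-benzyl-5-(2-hydroxyethyl)-4-methylthiazolium chloride and Et3N reaches a hindered aldehyde more easily and should close the same ring to racemic 14. The enantiomers are separated by preparative chromatography on a chiral stationary phase; the (3R) half is 14 and the (3S)-enantiomer F1 is set aside.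

**Step 4.** The hindered tertiary alkoxide may attack the donor-substituted fluoroarene too slowly, so that reversal of the dithiane addition or attack at the aldehyde consumes it. Fallback, from alkoxide 11 (made from 7) back to 12: use the more electrophilic difluoride 9, obtained as an isolated product when step 3 is run with one equivalent of benzyl alcohol. It should give the fluoro aryl ether F2, whose remaining activated fluoride is then replaced with benzyl alcohol and Cs2CO3 in DMF to give 12.

**Step 8.** Hydride abstraction may be slow because C-α sits next to an electron-poor quaternary carbinol, and DDQ may then consume the electron-rich enols instead. Fallback, from 14 back to 17: oxidise before the enols are freed and close the ring ionically. DDQ in AcOH/CH2Cl2 acts on the enol-ether-protected 14 to give the benzylic acetate F3 (both epimers). Then 2 M HCl in THF hydrolyses both enol ethers while the para-alkoxybenzylic acetate ionises and is captured by the cis enol oxygen, giving 17.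

**Step 2.** Electron transfer from the lithiated dithiane to the quinone (reduction, dithiane dimer) may compete with carbonyl addition. Fallback, from 4 back to 7: replace the quinone by its monoketal, which is much harder to reduce. 2,4,6-Trimethoxyphenol F4 is oxidised with PhI(OAc)2 in MeOH to 2,4,4,6-tetramethoxycyclohexa-2,5-dien-1-one F5. Lithiated 6 adds to its single ketone to give the ketal quinol F6, and dilute aqueous oxalic acid hydrolyses the ketal to 7.

**Step 15.** The ring may close through the other dione oxygen (on C-4', giving the linearly conjugated dienone), or acid may ionise the benzylic alcohol with loss of the cis relationship. Fallback, from 29 back to 31: fix the site by a leaving group. O-Methylation of 29 with Me3SiCHN2 in MeOH/toluene gives the cross-conjugated 6'-methyl enol ether F7 together with the linear 4'-methyl enol ether F9. They are separated, and F9 is returned to 29 by dilute acid. HF·pyridine frees the benzylic alcohol F8, and catalytic camphorsulfonic acid in toluene exchanges the methoxy group for the side-chain oxygen at C-6' only, giving 31.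

**Step 16.** The two ring benzylic C–O bonds (benzylic vinylogous esters) may be hydrogenolysed, or the enone saturated, in competition with O-debenzylation. Fallback, from 31 back to 32: non-reductive cleavage with BCl3 and pentamethylbenzene in CH2Cl2 at −78 °C, where the arene traps the benzyl cations. No new compound is formed.

## Further compounds

F1 | step 6 | (3S)-enantiomer of 14 | O=C1C=C(OC)C2(Oc3cc(OCc4ccccc4)cc(OCc4ccccc4)c3C(=O)[C@]2(O)Cc2ccc(OCc3ccccc3)cc2)C(OC)=C1
F2 | step 4 | 4-(benzyloxy)-2-fluoro-6-[(1-{2-[4-(benzyloxy)benzyl]-1,3-dithian-2-yl}-2,6-dimethoxy-4-oxocyclohexa-2,5-dien-1-yl)oxy]benzaldehyde | O=C1C=C(OC)C(Oc2cc(OCc3ccccc3)cc(F)c2C=O)(C2(Cc3ccc(OCc4ccccc4)cc3)SCCCS2)C(OC)=C1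
F3 | step 8 | benzylic acetate of 14 (both epimers at the acetoxy carbon) | O=C1C=C(OC)C2(Oc3cc(OCc4ccccc4)cc(OCc4ccccc4)c3C(=O)[C@@]2(O)C(OC(C)=O)c2ccc(OCc3ccccc3)cc2)C(OC)=C1
F4 | step 2 | 2,4,6-trimethoxyphenol | COc1cc(OC)c(O)c(OC)c1
F5 | step 2 | 2,4,4,6-tetramethoxycyclohexa-2,5-dien-1-one | COC1=CC(OC)(OC)C=C(OC)C1=O
F6 | step 2 | 1-{2-[4-(benzyloxy)benzyl]-1,3-dithian-2-yl}-2,4,4,6-tetramethoxycyclohexa-2,5-dien-1-ol | COC1=CC(OC)(OC)C=C(OC)C1(O)C1(Cc2ccc(OCc3ccccc3)cc2)SCCCS1
F7 | step 15 | 6'-methyl enol ether of 29 (cross-conjugated) | O=C1C=C2O[C@@H](c3ccc(OCc5ccccc5)cc3)[C@]3(O)C(=O)c4c(OCc5ccccc5)cc(OCc5ccccc5)cc4O[C@]23C(OC)=C1C[C@H](OCc1ccccc1)[C@H](c1ccc(OCc2ccccc2)cc1)O[Si](CC)(CC)CC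
F8 | step 15 | desilylated benzylic alcohol of F7 | O=C1C=C2O[C@@H](c3ccc(OCc5ccccc5)cc3)[C@]3(O)C(=O)c4c(OCc5ccccc5)cc(OCc5ccccc5)cc4O[C@]23C(OC)=C1C[C@H](OCc1ccccc1)[C@H](c1ccc(OCc2ccccc2)cc1)O
F9 | step 15 | 4'-methyl enol ether of 29 (linear isomer) | O=C1C(C[C@H](OCc2ccccc2)[C@H](c2ccc(OCc3ccccc3)cc2)O[Si](CC)(CC)CC)=C(OC)C=C2O[C@@H](c3ccc(OCc5ccccc5)cc3)[C@]3(O)C(=O)c4c(OCc5ccccc5)cc(OCc5ccccc5)cc4O[C@]123
F0 | step 16 | none | none
A1 | alternative 1 | penta-O-benzyl target (identical with 31) | O=C1C=C2O[C@@H](c3ccc(OCc5ccccc5)cc3)[C@]3(O)C(=O)c4c(OCc5ccccc5)cc(OCc5ccccc5)cc4O[C@]23C2=C1C[C@H](OCc1ccccc1)[C@H](c1ccc(OCc3ccccc3)cc1)O2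
A2 | alternative 2 | benzyl-protected tetracyclic core with one methoxy-enone arm | O=C1C=C2O[C@@H](c3ccc(OCc5ccccc5)cc3)[C@]3(O)C(=O)c4c(OCc5ccccc5)cc(OCc5ccccc5)cc4O[C@]23C(OC)=C1
A3 | alternative 3 | 3-O-triethylsilyl penta-O-benzyl target | O=C1C=C2O[C@@H](c3ccc(OCc5ccccc5)cc3)[C@]3(O[Si](CC)(CC)CC)C(=O)c4c(OCc5ccccc5)cc(OCc5ccccc5)cc4O[C@]23C2=C1C[C@H](OCc1ccccc1)[C@H](c1ccc(OCc3ccccc3)cc1)O2
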